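**Retrosynthetic overview**
- Target 16 comes from hydrogenolysis of the deca-benzyl precursor 15, whose two lactate C–O bonds are made by double Mitsunobu esterification of diacid 11 with the L-DOPA-derived (S)-hydroxy ester 14 (inversion to R).
- 11 comes from the two ring–aryl bonds at C3 and C4, made by twofold nickel-catalysed decarboxylative arylation of bis(N-hydroxyphthalimide) ester 5 with arylzinc 8, followed by acid removal of the 4-methoxybenzyl esters.
- 5 comes from 4, and 4 from dianhydride 1 and 4-methoxybenzyl alcohol 2 by alkaloid-directed opening of both anhydride rings at the C1 and C2 carbonyls (two ester C–O bonds, free acids on C3 and C4).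
- Feature used: in the cyclobutane C1–C4 of the target the carboxyl carbons on C1/C2 are trans, the aryls on C3/C4 are trans, and C1/C4 and C2/C3 are cis. This is the cis,trans,cis pattern of the maleic anhydride photodimer 1 (anhydride rings across C1/C4 and C2/C3), whose C1 and C2 carbonyls are exchanged by its twofold axis.
- Ring order: the cyclobutane is bought with 1 and no ring is formed afterwards; the two five-membered anhydride rings are opened in step 1.

Key step: step 1

Remark on the chemistry: quinidine is assumed to esterify the C1 and C2 carbonyls, by analogy with its sense on monocyclic cis-anhydrides. The absolute configuration of 4 would be checked once, and quinine would replace quinidine in the same procedure if the antipode were found.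

**Step 1**
Reactants: 1 cis,trans,cis-cyclobutane-1,2,3,4-tetracarboxylic dianhydride; 2 4-methoxybenzyl alcohol
Product: 4 (1R,2R,3R,4R)-3,4-bis{[(4-methoxyphenyl)methoxy]carbonyl}cyclobutane-1,2-dicarboxylic acid (esters on C1/C2 and acids on C3/C4 in target numbering), via monoester acid anhydride 3 (not isolated)
Conditions: quinidine (2.4 equiv), 2 (6 equiv), toluene, −50 °C, slurry to solution; cold 1 M HCl/EtOAc work-up (quinidine recovered from the aqueous phase); crystallisation
Reagents that add atoms: none
Why: The quinuclidine nitrogen of quinidine acts as general base and delivers the alcohol to one of the two enantiotopic carbonyls of a cis-fused succinic anhydride ring, the carboxylate leaving as its quinidinium salt; this is the alkaloid-mediated alcoholysis of meso anhydrides, known for cyclobutane-fused anhydrides and for benzylic alcohols. No ring is closed: both anhydride rings open and the cyclobutane is untouched. No stereocentre is created either; the four ring stereocentres of the achiral dianhydride become one enantiomeric array because the alkaloid chooses the carbonyl on C1 over its mirror-image partner on C4. In monoester 3 the carbonyls on C2 and C3 are constitutionally different, and since the C2 carbonyl is the twofold-axis image of the one already attacked, the same alkaloid should prefer it again, the C3 carbonyl being its mismatched choice. The step therefore needs one sense of carbonyl selection twice, and the twofold axis of 1 ensures that both events are matched. A wrong-sense event ends mostly in the achiral 1,3-diester, a regioisomer that is removed, so the enantiomeric purity of 4 should exceed that of a single opening.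

**Step 2**
Reactants: 4 (1R,2R,3R,4R)-3,4-bis{[(4-methoxyphenyl)methoxy]carbonyl}cyclobutane-1,2-dicarboxylic acid
Product: 5 bis(N-hydroxyphthalimide) ester of 4 at the C3 and C4 carboxyls (ring configuration of 4)
Conditions: N-hydroxyphthalimide (2.2 equiv), DIC (2.4 equiv), DMAP (0.1 equiv), CH2Cl2, 0 °C to rt
Reagents that add atoms: N-hydroxyphthalimide, O=C1c2ccccc2C(=O)N1O
Why: Carbodiimide (Steglich-type) esterification of the two free acids with N-hydroxyphthalimide gives the redox-active esters, and without strong base the 4-methoxybenzyl esters and the ring stereocentres are left alone.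

**Step 3**
Reactants: 6 4-bromo-1,2-bis(benzyloxy)benzene
Product: 8 [3,4-bis(benzyloxy)phenyl]zinc chloride (THF solution, used directly), via arylmagnesium bromide 7 (not isolated)
Conditions: Mg turnings, LiCl, THF, rt; then ZnCl2 (1 M in THF), 0 °C to rt
Reagents that add atoms: zinc chloride, Cl[Zn]Cl; magnesium, [Mg] (ends in 7 only)
Why: LiCl-assisted magnesium insertion into the aryl bromide followed by transmetalation to zinc gives the arylzinc chloride required for a Negishi-type coupling, and benzyl ethers tolerate both metals.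

**Step 4**
Reactants: 5 bis(N-hydroxyphthalimide) ester; 8 [3,4-bis(benzyloxy)phenyl]zinc chloride
Product: 10 bis(4-methoxybenzyl) (1R,2R,3R,4R)-3,4-bis[3,4-bis(benzyloxy)phenyl]cyclobutane-1,2-dicarboxylate, via monoaryl mono(NHPI) ester 9 (not isolated)
Conditions: NiCl2·glyme (40 mol%), 4,4′-di-tert-butyl-2,2′-bipyridine (80 mol%), 8 (6 equiv), THF/DMF, 25 °C
Reagents that add atoms: none
Why: In this nickel-catalysed decarboxylative Negishi arylation of redox-active esters, electron transfer from aryl-nickel(I) fragments each ester to a planar cyclobutyl radical that recombines with aryl-nickel(II) and reductively eliminates, so C3 and then C4 are re-made under substrate control, each aryl entering the ring face that carries one substituent rather than two (at C3 anti to the C4 activated ester and the transannular C1 ester, at C4 anti to the new C3 aryl and the transannular C2 ester), which should restore the cis,trans,cis pattern.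

**Step 5**
Reactants: 10 bis(4-methoxybenzyl) diaryl diester
Product: 11 (1R,2R,3R,4R)-3,4-bis[3,4-bis(benzyloxy)phenyl]cyclobutane-1,2-dicarboxylic acid
Conditions: TFA/CH2Cl2 (1:4), anisole (20 equiv), 0 °C
Reagents that add atoms: none
Why: Acidolysis of the 4-methoxybenzyl esters (loss of the stabilised benzylic cation, trapped by anisole) frees both acids without base, so the epimerisable C1 and C2 centres cis to their aryl neighbours are not touched and the benzyl aryl ethers remain.

**Step 6**
Reactants: 12 L-DOPA
Product: 13 (2S)-3-(3,4-dihydroxyphenyl)-2-hydroxypropanoic acid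
Conditions: NaNO2 (1.5 equiv), 1 M H2SO4, 0 °C to rt, under argon
Reagents that add atoms: water, O
Why: Diazotisation of an α-amino acid in aqueous acid (van Slyke-type deamination) replaces nitrogen by hydroxyl with net retention through two inversions assisted by the neighbouring carboxylate, so the S centre of L-DOPA is carried into 13.

**Step 7**
Reactants: 13 (2S)-3-(3,4-dihydroxyphenyl)-2-hydroxypropanoic acid
Product: 14 benzyl (2S)-3-[3,4-bis(benzyloxy)phenyl]-2-hydroxypropanoate
Conditions: BnBr (3.3 equiv), K2CO3 (3.5 equiv), DMF, rt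
Reagents that add atoms: benzyl bromide, BrCc1ccccc1
Why: Williamson O-alkylation under carbonate conditions benzylates the two phenols and the carboxylate but not the secondary alcohol, which potassium carbonate does not deprotonate.

**Step 8**
Reactants: 11 diaryl cyclobutane diacid; 14 benzyl (2S)-3-[3,4-bis(benzyloxy)phenyl]-2-hydroxypropanoate (2.4 equiv)
Product: 15 bis{(2R)-1-(benzyloxy)-3-[3,4-bis(benzyloxy)phenyl]-1-oxopropan-2-yl} (1R,2R,3R,4R)-3,4-bis[3,4-bis(benzyloxy)phenyl]cyclobutane-1,2-dicarboxylate
Conditions: PPh3 (3 equiv), DIAD (3 equiv), THF, 0 °C to rt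
Reagents that add atoms: none
Why: Mitsunobu esterification activates the secondary alcohol of 14 and not the cyclobutane acids, so each carboxylate displaces the oxyphosphonium group in an SN2 step with inversion (S to R) while C1 and C2, which would be at risk under acyl activation with base, stay fixed.

**Step 9**
Reactants: 15 deca-benzyl precursor
Product: 16 bis[(1R)-1-carboxy-2-(3,4-dihydroxyphenyl)ethyl] (1R,2R,3R,4R)-3,4-bis(3,4-dihydroxyphenyl)cyclobutane-1,2-dicarboxylate (CNP0163929.1)
Conditions: H2 (1 atm), 10% Pd/C, THF/MeOH, rt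
Reagents that add atoms: none
Why: Palladium-catalysed hydrogenolysis cleaves the eight benzyl aryl ethers and the two benzyl esters under neutral conditions, while the lactate ester links (not benzylic at oxygen) and the cyclobutane should survive.

**Compound list**
1 | cis,trans,cis-cyclobutane-1,2,3,4-tetracarboxylic dianhydride (achiral; anhydride rings across C1/C4 and C2/C3 on opposite faces) | O=C2[C@H]1[C@H](C(=O)O3)[C@H](C3=O)[C@H]1C(=O)O2 | starting material
2 | 4-methoxybenzyl alcohol | COc1ccc(CO)cc1 | starting material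
3 | monoester acid anhydride: C1 4-methoxybenzyl ester, C4 acid, C2/C3 anhydride intact | O=C(OCc1ccc(OC)cc1)[C@H]1[C@@H]2C(=O)OC(=O)[C@@H]2[C@H]1C(=O)O | intermediate (not isolated)
4 | (1R,2R,3R,4R)-3,4-bis{[(4-methoxyphenyl)methoxy]carbonyl}cyclobutane-1,2-dicarboxylic acid | O=C(OCc1ccc(OC)cc1)[C@H]1[C@H](C(=O)OCc2ccc(OC)cc2)[C@H](C(=O)O)[C@H]1C(=O)O | intermediate
5 | bis(1,3-dioxoisoindolin-2-yl) ester of 4 at the C3 and C4 carboxyls, 4-methoxybenzyl esters on C1 and C2 | O=C(OCc1ccc(OC)cc1)[C@H]1[C@H](C(=O)OCc2ccc(OC)cc2)[C@H](C(=O)ON2C(=O)c3ccccc3C2=O)[C@H]1C(=O)ON1C(=O)c2ccccc2C1=O | intermediate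
6 | 4-bromo-1,2-bis(benzyloxy)benzene | Brc1ccc(OCc2ccccc2)c(OCc2ccccc2)c1 | starting material
7 | [3,4-bis(benzyloxy)phenyl]magnesium bromide | Br[Mg]c1ccc(OCc2ccccc2)c(OCc2ccccc2)c1 | intermediate (not isolated)
8 | [3,4-bis(benzyloxy)phenyl]zinc chloride | Cl[Zn]c1ccc(OCc2ccccc2)c(OCc2ccccc2)c1 | intermediate
9 | monoaryl mono(NHPI) ester: aryl on C3 cis to the C2 ester, activated ester still on C4 | O=C(OCc1ccc(OC)cc1)[C@H]1[C@H](C(=O)OCc2ccc(OC)cc2)[C@H](c2ccc(OCc3ccccc3)c(OCc3ccccc3)c2)[C@H]1C(=O)ON1C(=O)c2ccccc2C1=O | intermediate (not isolated)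
10 | bis(4-methoxybenzyl) (1R,2R,3R,4R)-3,4-bis[3,4-bis(benzyloxy)phenyl]cyclobutane-1,2-dicarboxylate | O=C(OCc1ccc(OC)cc1)[C@H]1[C@H](C(=O)OCc2ccc(OC)cc2)[C@H](c2ccc(OCc3ccccc3)c(OCc3ccccc3)c2)[C@H]1c1ccc(OCc2ccccc2)c(OCc2ccccc2)c1 | intermediate
11 | (1R,2R,3R,4R)-3,4-bis[3,4-bis(benzyloxy)phenyl]cyclobutane-1,2-dicarboxylic acid | O=C(O)[C@H]1[C@H](C(=O)O)[C@H](c2ccc(OCc3ccccc3)c(OCc3ccccc3)c2)[C@H]1c1ccc(OCc2ccccc2)c(OCc2ccccc2)c1 | intermediate
12 | L-DOPA, (2S)-2-amino-3-(3,4-dihydroxyphenyl)propanoic acid | N[C@@H](Cc1ccc(O)c(O)c1)C(=O)O | starting material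
13 | (2S)-3-(3,4-dihydroxyphenyl)-2-hydroxypropanoic acid | O[C@@H](Cc1ccc(O)c(O)c1)C(=O)O | intermediate
14 | benzyl (2S)-3-[3,4-bis(benzyloxy)phenyl]-2-hydroxypropanoate | O[C@@H](Cc1ccc(OCc2ccccc2)c(OCc2ccccc2)c1)C(=O)OCc1ccccc1 | intermediate
15 | bis{(2R)-1-(benzyloxy)-3-[3,4-bis(benzyloxy)phenyl]-1-oxopropan-2-yl} (1R,2R,3R,4R)-3,4-bis[3,4-bis(benzyloxy)phenyl]cyclobutane-1,2-dicarboxylate | O=C(O[C@H](Cc1ccc(OCc2ccccc2)c(OCc2ccccc2)c1)C(=O)OCc1ccccc1)[C@H]1[C@H](C(=O)O[C@H](Cc2ccc(OCc3ccccc3)c(OCc3ccccc3)c2)C(=O)OCc2ccccc2)[C@H](c2ccc(OCc3ccccc3)c(OCc3ccccc3)c2)[C@H]1c1ccc(OCc2ccccc2)c(OCc2ccccc2)c1 | intermediate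
16 | bis[(1R)-1-carboxy-2-(3,4-dihydroxyphenyl)ethyl] (1R,2R,3R,4R)-3,4-bis(3,4-dihydroxyphenyl)cyclobutane-1,2-dicarboxylate | O=C(O[C@H](Cc1ccc(O)c(O)c1)C(=O)O)[C@H]1[C@H](C(=O)O[C@H](Cc2ccc(O)c(O)c2)C(=O)O)[C@H](c2ccc(O)c(O)c2)[C@H]1c1ccc(O)c(O)c1 | target

**Step count**
Total steps: 9. Longest linear sequence: 6 (steps 1, 2, 4, 5, 8, 9).

**Steps most likely to fail**

1. Step 1. Slow dissolution of the dianhydride may let uncatalysed alcoholysis compete, or the second opening may be steered by the first-formed carboxylate rather than by the alkaloid, so that enantiomeric purity drops and opening at the wrong carbonyl grows. Fallback, from 1 and 2, returning at 4: both rings would be opened without chiral control (2, Et3N, cat. DMAP, THF, rt) to give racemic 1,2-diester, that is 4 together with its antipode F2, beside the achiral 1,3-bis(4-methoxybenzyl) ester F1, which would be removed by crystallisation. The racemate would then be resolved by fractional crystallisation of the bis(1-phenylethylammonium) salt of 4 F3 (using the amine enantiomer that gives the less soluble salt with the wanted acid), and cold dilute HCl would return 4.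

2. Step 4. Facial discrimination in one of the two radical captures may be insufficient, or the second activated ester may be reduced before the first radical is captured, with loss of both carboxyls. Fallback, from 5, returning at 11 (steps 4 and 5 are bypassed), in which the aryls are placed by cis-specific cyclopalladation instead of radical capture:
   - Reductive decarboxylation of 5 (NiCl2·6H2O, dtbbpy, Zn, PhSiH3, THF/DMF/iPrOH) would give bis(4-methoxybenzyl) (1R,2R)-cyclobutane-1,2-dicarboxylate F4.
   - TFA/anisole would give (1R,2R)-cyclobutane-1,2-dicarboxylic acid F5.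
   - Coupling with 8-aminoquinoline (EDC, HOBt) would give the bis(quinolin-8-yl)amide F6.
   - Pd(OAc)2/AgOAc-mediated β-C–H arylation with 1,2-bis(benzyloxy)-4-iodobenzene F7 (from 6 by n-BuLi then I2) would replace, on C3 and on C4, the hydrogen cis to the neighbouring amide and give the diaryl bis-amide F8 with the target ring pattern.
   - Activation as the bis(N-Boc) imide F9 (Boc2O, DMAP, MeCN) and cleavage with LiOH/H2O2 at 0 °C would give 11.

3. Step 8. β-Elimination of the activated β-aryl lactate may compete, or the second esterification at a carboxyl cis to an aryl group may stall. Fallback, from 14 and 11, returning at 15: 14 would be converted into benzyl (2S)-3-[3,4-bis(benzyloxy)phenyl]-2-(trifluoromethanesulfonyloxy)propanoate F10 (Tf2O, 2,6-lutidine, CH2Cl2, −78 °C). The bis-caesium salt of 11 (Cs2CO3, 1 equiv, DMF) would then be alkylated with F10 at 0 °C, the carboxylate displacing triflate with inversion to give 15 without activation of the cyclobutane carboxyls.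

**Further compounds**
F1 | step 1 | achiral 1,3-bis(4-methoxybenzyl) ester (esters on C1 and C3, acids on C2 and C4) | O=C(OCc1ccc(OC)cc1)[C@H]1[C@H](C(=O)O)[C@H](C(=O)OCc2ccc(OC)cc2)[C@H]1C(=O)O
F2 | step 1 | antipode of 4, (1S,2S,3S,4S) | O=C(OCc1ccc(OC)cc1)[C@@H]1[C@@H](C(=O)OCc2ccc(OC)cc2)[C@@H](C(=O)O)[C@@H]1C(=O)O
F3 | step 1 | bis(1-phenylethylammonium) salt of 4 (one amine enantiomer, its stereocentre left unspecified in the SMILES) | O=C(OCc1ccc(OC)cc1)[C@H]1[C@H](C(=O)OCc2ccc(OC)cc2)[C@H](C(=O)[O-])[C@H]1C(=O)[O-].CC([NH3+])c1ccccc1.CC([NH3+])c1ccccc1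
F4 | step 4 | bis(4-methoxybenzyl) (1R,2R)-cyclobutane-1,2-dicarboxylate | O=C(OCc1ccc(OC)cc1)[C@H]1[C@H](C(=O)OCc2ccc(OC)cc2)CC1
F5 | step 4 | (1R,2R)-cyclobutane-1,2-dicarboxylic acid | O=C(O)[C@H]1[C@H](C(=O)O)CC1
F6 | step 4 | (1R,2R)-N,N′-di(quinolin-8-yl)cyclobutane-1,2-dicarboxamide | O=C(Nc1cccc2cccnc12)[C@H]1[C@H](C(=O)Nc2cccc3cccnc23)CC1
F7 | step 4 | 1,2-bis(benzyloxy)-4-iodobenzene | Ic1ccc(OCc2ccccc2)c(OCc2ccccc2)c1
F8 | step 4 | (1R,2R,3R,4R)-3,4-bis[3,4-bis(benzyloxy)phenyl]-N,N′-di(quinolin-8-yl)cyclobutane-1,2-dicarboxamide | O=C(Nc1cccc2cccnc12)[C@H]1[C@H](C(=O)Nc2cccc3cccnc23)[C@H](c2ccc(OCc3ccccc3)c(OCc3ccccc3)c2)[C@H]1c1ccc(OCc2ccccc2)c(OCc2ccccc2)c1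
F9 | step 4 | bis(N-tert-butoxycarbonyl) derivative of F8 | O=C(N(C(=O)OC(C)(C)C)c1cccc2cccnc12)[C@H]1[C@H](C(=O)N(C(=O)OC(C)(C)C)c2cccc3cccnc23)[C@H](c2ccc(OCc3ccccc3)c(OCc3ccccc3)c2)[C@H]1c1ccc(OCc2ccccc2)c(OCc2ccccc2)c1
F10 | step 8 | benzyl (2S)-3-[3,4-bis(benzyloxy)phenyl]-2-(trifluoromethanesulfonyloxy)propanoate | O=S(=O)(O[C@@H](Cc1ccc(OCc2ccccc2)c(OCc2ccccc2)c1)C(=O)OCc1ccccc1)C(F)(F)F
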